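**Counting reagent.** I counted the reagent. Substrate here meets reagent that is itself consumed, so I took κ·R as a pseudo-first-order constant of substrate, with R the reagent left in both phases together, per volume of the first phase.

| setting | alder | ash | elm | flask |
|---|---|---|---|---|
| substrate | 0.050 M | 0.050 M | 0.075 M | 0.050 M |
| reagent in the second phase | 0.50 equiv | 0.75 equiv | 1 equiv | 1.00 equiv |
| remark | run made earlier | run made earlier | run made earlier |  |
| time |  |  |  | 3.0 d |
| volume of the second phase over the first |  |  |  | 2.0 |

- alder (time / h: target / %, substrate / %): 3.00: 2.5, 98.1; 6.00: 4.0, 94.7; 12.0: 8.5, 88.4; 25.0: 15.4, 79.7; 40.0: 19.8, 73.3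
- ash (time / h: target / %, substrate / %): 4.00: 5.6, 95.4; 10.0: 11.3, 85.9; 20.0: 17.7, 75.8; 30.0: 22.8, 68.6; 40.0: 27.7, 62.2
- elm (time / h: target / %, substrate / %): 3.00: 5.5, 91.6; 6.00: 12.7, 84.3; 12.0: 21.4, 72.1; 25.0: 31.9, 54.9; 40.0: 38.2, 43.0

(scatter of a reading: 0.5 percentage points)

- in the second phase: reagent in the second phase; everything else is in the first
- charges count per volume of the first phase; a concentration in a rate is the amount of a species over the volume of its own phase; every rate counts per litre of the first phase
- on the list of suspects stand: target <-> isomer of the product; reagent in the reaction phase + target -> over-reacted product; reagent in the reaction phase <-> reagent in the second phase; substrate + reagent in the reaction phase -> target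
- the earlier runs hold the two phases in the same ratio of volumes as the flask asked about

- dusk: doubling the transfer coefficient of the reagent in the second phase, all else as stated
- winter: doubling the amount of reagent in the second phase, all else as stated

* how much target there is at 3.0 d, in percent of the substrate charged
* the change that raises the amount of target at 3.0 d, in percent of the substrate charged most ("none" if none brings more than 2 percentage points) (dusk / winter / none)
* amount of target at 3.0 d, in percent of the substrate charged, after dusk

**First way.** Elm was charged equally, so the reciprocal of S, the fraction of substrate left, should climb from unity by κct, as in step growth, with c the charge and t the time. Its last reading gave 0.442 M⁻¹ h⁻¹ for κ, the apparent constant of substrate with reagent counted in both phases. The flask is charged equally too, so I reckoned S at 38.6% for it.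

**Second way.** For the flask I then replaced the reagent curve by the mean of its start and end, 0.0346 M. The exponential of −κ·R·t then gave 33.3%, so the two ways parted. The chord cheats: the hyperbola sags under it, and its true time mean is 0.0299 M, lower than the chord's mean. I kept the first way.

**Target share.** Elm's last reading, at 57.0% conversion, held target as 67.0% of the converted substrate. Applied to the flask, that share gave me 41.1% target.

**The forecast.** The forecast said 43%, 1.9 percentage points above mine, with winter as best and 43.3% after dusk, judging “Dusk changes almost nothing”.

**What stood.** The flask gave 40.6% target at 3.0 d and 40.8% after dusk, and winter gained 4.8 points against 0.15 points for dusk; that choice would fall if a run showed winter gaining under 2 points.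

    target ⇌ isomer of the product (K = 0.270, k = 0.273 h⁻¹)
    reagent in the reaction phase + target → over-reacted product (k = 0.492 M⁻¹ h⁻¹)
    reagent in the reaction phase ⇌ reagent in the second phase, rate k3*([reagent in the reaction phase] - [reagent in the second phase]/K3) per volume of the first phase (partition coefficient = 0.770, kL = 0.738 h⁻¹)
    substrate + reagent in the reaction phase → target (k = 1.25 M⁻¹ h⁻¹)

**Two clocks.** At 3.00 d the flask's substrate half-life by its step was 4.0 d, longer than the time elapsed, while target's forward half-life towards isomer was 0.11 d, far shorter. With the reagent then left in both phases of the flask, κ gave that substrate half-life as 4.37 d. For a neighbour flask with the same charges, read at 20 h, κ gave 69.4% substrate, and that neighbour held 68.7%.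

The earlier runs and the new flask were computed with made-up constants.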